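## Structural features

The target is a cis-fused eremophilane: ring A (C1 to C5 plus C10) and ring B (C5 to C10) share the C5–C10 bond, and H10 and the C5 methyl (C14) lie on the same face (called β below). Five stereocentres are contiguous (C3, C4, C5, C10, C9) and the sixth, C7, faces C9 across the C8 ketone; C5 is quaternary and is flanked by the tertiary centres C4 and C10. In the chair–chair conformer with C14 axial on ring A, the C15 methyl, both ester oxygens (3α, 9β) and the 7β-isopropenyl group are equatorial. C7 and C9, both α to the ketone, therefore already have their preferred configurations, whereas C4, C5 and C10 cannot be corrected by equilibration. The fragile groups are the two angelates (Z to E isomerisation), the α-acyloxy ketone (acyl shift, enediol formation) and above all the α-isopropenyl ketone, whose C7–H is both α to the carbonyl and allylic, so that base can epimerise it or move the double bond into conjugation. The real difficulty is twofold: the C4–C5–C10 triad with its cis ring fusion must come from C–C bond formation, and the C3 oxygen sits on the α-face, cis to C6, which is the face from which a hydride is expected to attack a C3 ketone, so simple reduction should give the wrong epimer. The key step uses the fact that the ring A triad, with cis C14/C15 and with C6 cis to C9, is the endo adduct of (E)-2-methylbut-2-enal across C3–C4 and C5–C10. A second feature is used later: C6 and the C3 oxygen are 1,3-cis on ring A, so an oxygen on C6 can form the C3–O bond intramolecularly with inversion.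

## Logic of the disconnections

31 to 27 and 28. Both ester C–O bonds (at O3 and O9) are cut first, because the Z-enoates are the groups most easily isomerised and should meet as few reagents as possible. This removes ten carbons, two molecules of 28, and leaves a diol in which all six stereocentres are in place. The forward acylation must avoid a nucleophilic acyl-transfer catalyst and strong base, so that neither the Z double bonds nor C7 move.

27 to 26 to 25. The O9 silyl ether is restored, then the C6–H and C7–H bonds are cut to a C6=C7 enone. Conjugate hydride delivery is the one way to saturate this bond while C11=C12 stays, and it takes C7 off the list of stereocentres to be carried. The forward step must add hydride 1,4 to a neopentyl β-carbon and protonate the dienolate at C7, not at C12, to give the equatorial isopropenyl group.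

25 to 22. The C6=C7 bond is cut as an intramolecular aldol condensation, and C6 returns to the aldehyde level, masked as a methyl acetal in which the C3 oxygen bridges to C6. C7 is the natural nucleophile (α to the ketone and allylic) and C6 is a non-enolisable aldehyde. Ring B disappears and the problem becomes a monocyclic ring A with a side chain on C10. The forward step needs O9 blocked, since a free O9 would lock C6 into a second acetal ring.

22 to 21 to 14 and 18; 18 to 15 and 16. The ketone is masked as a dithioacetal and the C8–C9 bond is cut between the C9 aldehyde carbon and an acyl anion that already carries C7 and the isopropenyl unit. This is the convergent cut: C9 with its oxygen and all remaining carbons arrive in one operation, and 18 comes from two commercial compounds. The forward addition must beat enolisation of the α-branched aldehyde and must follow the Felkin–Anh sense set by C10, which is the sense the target needs.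

14 to 13 to 12. Only the oxidation level and protection at C9 change. The demand is that neither step is acidic, because a free O9–H next to the acetal could close a second ring onto C6.

12 to 10 to 9 to 8. The O–C3 bond of the bridge is cut. Hydride reduction of the C3 ketone is expected to come from the α-face and give the 3β-alcohol; the cut turns this into an advantage, because an oxygen on C6, 1,3-diaxial to C3, can displace a 3β-sulfonate from the rear. The C3 configuration is thereby derived from C5, and the same operation protects C6 and O3. The forward step needs a free, non-enolisable aldehyde at C6 at the moment of closure and an equatorial leaving group.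

8 to 7 to 6 to 5. The C3 oxygen is traced back to the only allylic methylene of a cyclohexene (allylic oxidation, then alkene hydrogenation, in the forward sense), and the acetal back to the aldehyde. The gain is an intermediate with no functionality on ring A beyond one alkene. The demands are site selectivity for C3 over C1 and C10 and non-basic handling, since C4 becomes α to a ketone.

5 to 3 and 4. C3–C4 and C5–C10 are cut in a retro-[4+2]. Three contiguous stereocentres, the quaternary one included, and ring A reduce to two achiral five-carbon pieces. The forward step must be ortho-regioselective, endo-selective and selective for one enantioface.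

3 to 2 to 1. The O–Si bond and the reduction level of C9 are adjusted; nothing stereochemical is involved.

## Other disconnections considered

Alternative 1: The cut is C1–C10 in ring A, taken as a retro-[3,3] shift that reconnects C3 to C8. The cis-decalin folds back into the bicyclo[2.2.2]octenyl vinyl carbinol A1 (bridgeheads C5 and C8; vinyl and C4 methyl both on the side of the C9=C10 bridge). Forward, the potassium alkoxide of A1 (KH, 18-crown-6) would undergo an anionic oxy-Cope shift through a boat-like array: C1–C10 forms, C3–C8 breaks, and protonation of the enolate would give A2, the cis-fused C3 ketone with a C8=C9 methyl enol ether.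
- In its favour: the cis ring fusion is enforced by the bicycle, which is the equal of the endo control in the chosen plan. The C3 carbonyl arrives directly, so the site-selectivity question of the allylic oxidation (step 5) does not arise; on this point the alternative is the better one. The regiodefined enol ether could be oxidised at C9 by a Rubottom-type reaction, at least the equal of the acyl-anion addition.
- Against it here: A1 must itself be assembled by an earlier [4+2] step that places the C4 methyl on the alkene side, followed by a vinyl addition from the face that this methyl hinders. An enantioselective version of that earlier cycloaddition is less well founded than the oxazaborolidinium-catalysed addition of an α-substituted enal, so the absolute configuration would probably rest on a resolution. The C3 ketone of A2 faces the same facial bias as 8, and the isopropenyl group would have to be introduced at C7 by enolate chemistry on a ketone with a second, oxygenated α-carbon.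
- Comparison: both plans make the quaternary C5 and ring A in a pericyclic step and both are mechanistically reliable. The alternative reaches a bicycle sooner but spends more steps on C7 and the absolute configuration, so no net saving is expected.

Alternative 2: The cut is C5–C6, which opens ring B to the bis-enone A3, a 2,3-dimethylcyclohex-2-enone carrying a 2-oxobut-3-enyl chain on C10. Forward, cathodic reduction of the vinyl ketone would give a radical anion whose β-carbon (C6) adds to C5 of the ring enone; a second electron and two protons would give A4, the cis-fused 3,8-dione.
- In its favour: A3 has a single stereocentre and needs no protecting groups. C5 becomes quaternary under reagent-free conditions, and C4, α to a ketone in A4, can settle in the equatorial configuration the target needs. The step count to the decalin is lower than in the chosen plan, which is a real advantage.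
- Against it: only the chain conformation decides whether C6 adds cis or trans to the C10 substituent, so the ring fusion would rest on an uncontrolled ratio, whereas the chosen plan fixes it in a concerted step. Addition to a tetrasubstituted β-carbon must compete with hydrodimerisation and simple reduction of the vinyl ketone. A4 has no oxygen at C9 and no carbon at C7, so both α-positions of the C8 ketone must be functionalised regioselectively in the presence of a second ketone, and the C3 reduction problem remains.
- Comparison: shorter and more convergent to the skeleton, but the stereochemical and regiochemical burden moves to later steps with less control, which would probably cost more steps than are saved.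

Alternative 3: The cut is C4–C5, which opens ring A and aromatises ring B to the catechol mono-ether A5, in which a trans-epoxide (C3–C4) is tethered to C10 by two methylene groups. Forward, the potassium phenoxide at the C8 oxygen (KOt-Bu) would attack the epoxide carbon C4 through its para carbon C5 with inversion; ring A closes and ring B becomes the cross-conjugated dienone A6.
- In its favour: both ring B oxygens are present from the start. The epoxide carries the absolute configuration of C3 and C4 and delivers the 3α-hydroxyl directly, which is clearly better than the reduction and inversion sequence (steps 7 to 9) of the chosen plan. C5 becomes quaternary in the same step.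
- Against it: the para carbon can reach either epoxide carbon, and the 5-exo opening at C3, which would give a five-membered ring with the carbinol outside it, is the trajectory normally preferred over the 6-endo opening at C4. The ortho carbon C9 sits next to the tether as well and competes with C5, and intermolecular O-alkylation is a further leak. The configuration at C5 depends only on the tether conformation. Syn reduction of the tetrasubstituted C9=C10 enol ether of A6 would set H9 cis to H10 and require later epimerisation at C9, and the isopropenyl group would have to be attached to the α-carbon of a dienone.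
- Comparison: structurally this alternative handles C3 and C9 oxygenation more elegantly; mechanistically its key step carries a regiochemical risk that the Diels–Alder reaction does not; the step count after A6 would be similar to that of the chosen plan after 14.

Key step: step 3

Remark: eremophilane numbering is kept for every intermediate; β is the face of ring A that carries C14; the acetal carbon C6 of 12 to 14 and 20 to 23 (and C6/C7 of 24) is expected as an epimer mixture and is left undefined in the SMILES, because C6 ends as a methylene group.

## Route

Step 1
Reactants: 1 (E)-penta-2,4-dienoic acid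
Product: 2 (E)-penta-2,4-dien-1-ol
Conditions: LiAlH4, Et2O, 0 °C to rt; H2O work-up
Reagents that add atoms: none
Why: Hydride reduction of a carboxylic acid to the primary alcohol; delivery from the carboxylate-bound aluminate is 1,2, so the conjugated diene and its E geometry should be kept at low temperature.

Step 2
Reactants: 2 (E)-penta-2,4-dien-1-ol
Product: 3 (E)-tert-butyldimethyl(penta-2,4-dienyloxy)silane
Conditions: TBSCl, imidazole, CH2Cl2, 0 °C to rt
Reagents that add atoms: tert-butyldimethylsilyl chloride, CC(C)(C)[Si](C)(C)Cl
Why: Imidazole-promoted silylation of a primary alcohol; the silyl ether makes the diene a 1-alkyl butadiene with a non-coordinating, acid-tolerant oxygen.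

Step 3
Reactants: 3 (E)-tert-butyldimethyl(penta-2,4-dienyloxy)silane; 4 tiglaldehyde
Product: 5 (1R,2S,6S)-2-[(tert-butyldimethylsilyloxy)methyl]-1,6-dimethylcyclohex-3-ene-1-carbaldehyde
Conditions: (R)-3,3-diphenyl-1-(o-tolyl)tetrahydro-1H,3H-pyrrolo[1,2-c][1,3,2]oxazaborole (20 mol%), Tf2NH (18 mol%), CH2Cl2, −78 to −20 °C
Reagents that add atoms: none
Why: Protonation of the oxazaborolidine by Tf2NH gives a cationic boron Lewis acid that binds the formyl oxygen of 4 anti to the alkenyl group, with the formyl C–H held against the ring oxygen, so that the s-trans enal lies over one C-aryl group. The cycloaddition is a concerted, asynchronous, suprafacial [4+2] in which the unsubstituted diene terminus bonds to the β-carbon first (C3–C4) and C5–C10 follows; ring A closes as the six-membered cycloaddition ring. The closest known reaction type is the cationic oxazaborolidine-catalysed Diels–Alder addition of α-substituted enals to 1-substituted butadienes. C4 and C5 are tied together by the E geometry of 4, which is transferred suprafacially into cis C14/C15. C10 is set relative to C5 by the endo orientation of the boron-bound formyl group over the E-diene, which places C6 cis to C9. The absolute sense comes from the catalyst: in the (R) series the aryl shield should cover the Cα re face, so the diene adds to the si face and gives (1R,2S,6S)-5, while the enantiomeric catalyst would give the mirror image. The step needs ortho regiochemistry (secured by the alkyl donor on the diene terminus that bonds to Cα), endo selectivity (secondary overlap of the activated formyl group) and one enantioface (the aryl shield). Tf2NH activation with its non-coordinating counter-ion supplies the reactivity that the β-substituted enal needs at temperatures where the silyl ether is not ionised.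

Step 4
Reactants: 5 (1R,2S,6S)-2-[(tert-butyldimethylsilyloxy)methyl]-1,6-dimethylcyclohex-3-ene-1-carbaldehyde
Product: 6 C6 dimethyl acetal of 5
Conditions: MeOSiMe3 (3 equiv), TMSOTf (5 mol%), CH2Cl2, −78 to −30 °C; pyridine quench
Reagents that add atoms: methoxytrimethylsilane (two equivalents are incorporated), CO[Si](C)(C)C
Why: Silyl triflate-catalysed acetalisation of an aldehyde with an alkoxysilane; the aprotic, low-temperature conditions keep the primary silyl ether and the alkene, and the acetal shields the aldehyde from the oxidant of step 5 and the hydride of step 7.

Step 5
Reactants: 6 C6 dimethyl acetal of 5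
Product: 7 ring A enone (C1=C2–C3=O) with C6 dimethyl acetal
Conditions: Rh2(cap)4 (cap = caprolactamate, 1 mol%), t-BuOOH (5.5 M in decane, 5 equiv), K2CO3 (solid, 0.5 equiv), CH2Cl2, rt
Reagents that add atoms: tert-butyl hydroperoxide, CC(C)(C)OO
Why: Radical allylic oxidation: the tert-butylperoxyl radical abstracts hydrogen from C3, the only allylic methylene (the tertiary C10–H is shielded by the quaternary C5), and the mixed peroxide collapses to the conjugated ketone. No stereocentre is formed, but C4 becomes α to a ketone, so 7 is handled without soluble base.

Step 6
Reactants: 7 ring A enone (C1=C2–C3=O) with C6 dimethyl acetal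
Product: 8 ring A C3 ketone with C6 dimethyl acetal
Conditions: H2 (1 atm), 10% Pd/C, EtOAc, rt
Reagents that add atoms: none
Why: Heterogeneous hydrogenation of the disubstituted enone alkene; C1 and C2 become methylene groups, no stereocentre is formed, and the neutral medium should leave C4 untouched.

Step 7
Reactants: 8 ring A C3 ketone with C6 dimethyl acetal
Product: 9 3β-alcohol of ring A (OH cis to C14 and C15)
Conditions: LiBH(s-Bu)3 (L-Selectride), THF, −78 °C; H2O
Reagents that add atoms: none
Why: Bulky-hydride reduction under steric approach control: in the chair with the C6 acetal equatorial, the axial C14 methyl blocks the β-face of C3, so hydride should enter equatorially from the α-face and place the oxygen β. The other chair has its α-face blocked by the axial acetal and its β-face hindered by the axial C15 methyl, so it should react more slowly.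

Step 8
Reactants: 9 3β-alcohol of ring A (OH cis to C14 and C15)
Product: 10 3β-methanesulfonate of 9
Conditions: MsCl, Et3N, CH2Cl2, 0 °C
Reagents that add atoms: methanesulfonyl chloride, CS(=O)(=O)Cl
Why: Sulfonylation through sulfene, which works on hindered secondary alcohols and retains the C3 configuration; the β-oxygen becomes a leaving group that is equatorial in the chair with C6 axial.

Step 9
Reactants: 10 3β-methanesulfonate of 9
Product: 12 2-[(tert-butyldimethylsilyloxy)methyl]-7-methoxy-1,8-dimethyl-6-oxabicyclo[3.2.1]octane (oxygen bridge from C6 to C3α), via 3β-mesyloxy aldehyde 11 (not isolated)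
Conditions: TESOTf, 2,4,6-collidine, CH2Cl2, 0 °C; H2O; crude 11, NaOMe, MeOH, 0 °C to rt
Reagents that add atoms: water, O; sodium methoxide, [Na+].[O-]C
Why: Silyl triflate/collidine cleavage of the dimethyl acetal frees the aldehyde without acid, so the primary silyl ether and the mesylate survive. Methoxide then adds to the non-enolisable aldehyde, and the hemiacetal alkoxide, axial on C5, displaces the equatorial mesylate from the rear (intramolecular SN2, 5-exo-tet, Williamson type), which inverts C3 to the 3α-oxygen. Elimination is disfavoured because an equatorial leaving group has no anti-periplanar hydrogen.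

Step 10
Reactants: 12 2-[(tert-butyldimethylsilyloxy)methyl]-7-methoxy-1,8-dimethyl-6-oxabicyclo[3.2.1]octane
Product: 13 (7-methoxy-1,8-dimethyl-6-oxabicyclo[3.2.1]octan-2-yl)methanol
Conditions: TBAF, THF, 0 °C to rt
Reagents that add atoms: none
Why: Fluoride desilylation of a primary silyl ether; the medium is basic, which matters because acid would let the free C9 hydroxyl close a second acetal ring onto C6.

Step 11
Reactants: 13 (7-methoxy-1,8-dimethyl-6-oxabicyclo[3.2.1]octan-2-yl)methanol
Product: 14 7-methoxy-1,8-dimethyl-6-oxabicyclo[3.2.1]octane-2-carbaldehyde
Conditions: (COCl)2, DMSO, CH2Cl2, −78 °C; Et3N, −78 to 0 °C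
Reagents that add atoms: none
Why: Swern oxidation; the low temperature and amine base keep the acetal intact and should not epimerise the α-stereocentre C10, whose formyl group is equatorial on the locked chair.

Step 12
Reactants: 15 1,3-dithiane; 16 3-chloro-2-methylpropene
Product: 18 2-(2-methylprop-2-en-1-yl)-1,3-dithiane, via 2-lithio-1,3-dithiane 17 (not isolated)
Conditions: n-BuLi, THF, −30 °C; then 16, −78 °C to rt
Reagents that add atoms: none
Why: Corey–Seebach alkylation: the sulfur-stabilised anion displaces the primary allylic chloride by SN2.

Step 13
Reactants: 14 7-methoxy-1,8-dimethyl-6-oxabicyclo[3.2.1]octane-2-carbaldehyde; 18 2-(2-methylprop-2-en-1-yl)-1,3-dithiane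
Product: 21 C9 tert-butyldimethylsilyl ether of the C8-dithiane carbinol, via lithiated dithiane 19 (not isolated), via lithium alkoxide 20 (not isolated)
Conditions: 18 (1.3 equiv), n-BuLi, THF, −30 °C; then 14, −78 °C; then TBSOTf, −78 to 0 °C
Reagents that add atoms: tert-butyldimethylsilyl triflate, CC(C)(C)[Si](C)(C)OS(=O)(=O)C(F)(F)F
Why: Corey–Seebach acyl-anion addition to an aldehyde. Under Felkin–Anh control the bulky nucleophile enters anti to the quaternary C5 and past H10, which gives the C9 configuration of the target. The alkoxide is silylated in the same flask so that O9 can never form a second acetal ring with C6.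

Step 14
Reactants: 21 C9 tert-butyldimethylsilyl ether of the C8-dithiane carbinol
Product: 22 C8 ketone with C7H2–isopropenyl chain, C9 silyl ether and bridged C6 acetal
Conditions: MeI, CaCO3, MeCN/H2O (9:1), 45 °C
Reagents that add atoms: water, O
Why: Alkylative hydrolysis of the dithioacetal (S-methylation, then water); the carbonate buffers the HI, so the acetal, the silyl ether and the 1,1-disubstituted alkene should survive.

Step 15
Reactants: 22 C8 ketone with C7H2–isopropenyl chain, C9 silyl ether and bridged C6 acetal
Product: 25 3α-hydroxy-9β-(tert-butyldimethylsilyloxy)-10βH-eremophila-6,11-dien-8-one, via bridged lactol 23 (not isolated), via aldol 24 (not isolated)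
Conditions: Amberlyst-15, THF/H2O (10:1), rt; filter; K2CO3 (0.5 equiv), MeOH, 0 °C to rt
Reagents that add atoms: none
Why: Mild acid hydrolysis of the furanoside-type acetal frees the C6 aldehyde as its lactol with O3; carbonate then forms the dienolate at the doubly activated C7, which closes ring B by an intramolecular aldol addition (6-(enolendo)-exo-trig), and E1cB dehydration gives the cross-conjugated dienone. The cis ring fusion is inherited from 5, and closure through C9 is impossible because it would give a four-membered ring. Reversible oxa-Michael addition of the 3α-hydroxyl to C6 would force ring A into the chair with C15 axial and would cost the diene conjugation, so the open dienone should prevail at equilibrium.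

Step 16
Reactants: 25 3α-hydroxy-9β-(tert-butyldimethylsilyloxy)-10βH-eremophila-6,11-dien-8-one
Product: 26 3α-hydroxy-9β-(tert-butyldimethylsilyloxy)-10βH-eremophil-11-en-8-one (7β-isopropenyl)
Conditions: [(Ph3P)CuH]6 (0.5 equiv), H2O (5 equiv), THF/benzene, rt
Reagents that add atoms: none
Why: Copper hydride conjugate reduction: hydride adds to C6, the β-carbon of the enone, and leaves the cross-conjugated C11=C12 bond alone. The dienolate is protonated kinetically at C7 (the α-carbon), axially in the half-chair that leads to the all-equatorial decalin, to give the 7β-isopropenyl ketone, which is also the thermodynamically preferred C7 epimer.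

Step 17
Reactants: 26 3α-hydroxy-9β-(tert-butyldimethylsilyloxy)-10βH-eremophil-11-en-8-one
Product: 27 3α,9β-dihydroxy-10βH-eremophil-11-en-8-one
Conditions: HF·pyridine, pyridine, THF, 0 °C to rt
Reagents that add atoms: none
Why: Buffered fluoride desilylation of the α-silyloxy ketone; the medium is non-basic, so C7 should neither epimerise nor lose its double bond to conjugation.

Step 18
Reactants: 27 3α,9β-dihydroxy-10βH-eremophil-11-en-8-one; 28 angelic acid
Product: 31 3α,9β-bis[(Z)-2-methylbut-2-enoyloxy]-10βH-eremophil-11-en-8-one (CNP0174755.1), via mixed anhydride 29 (not isolated), via 3-monoangelate 30 (not isolated)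
Conditions: 28 (3 equiv), 2,4,6-trichlorobenzoyl chloride (3 equiv), Et3N (3 equiv), toluene, rt; then 27, 80 °C
Reagents that add atoms: angelic acid (second equivalent of 28), C/C=C(/C)C(=O)O
Why: Yamaguchi-type mixed-anhydride esterification run without a nucleophilic acyl-transfer catalyst: each hydroxyl attacks the less hindered angeloyl carbonyl of one molecule of 29, and because no acylpyridinium or conjugate-addition intermediate forms, the Z geometry should be kept. Two molecules of 29 are consumed, one per hydroxyl; the ordinary secondary C3 hydroxyl is expected to react first and the carbonyl-deactivated C9 hydroxyl second, and since both are equatorial one operation should carry both acylations.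

## Compound list

1 | (E)-penta-2,4-dienoic acid | C=C/C=C/C(=O)O | starting material
2 | (E)-penta-2,4-dien-1-ol | C=C/C=C/CO | intermediate
3 | (E)-tert-butyldimethyl(penta-2,4-dienyloxy)silane | C=C/C=C/CO[Si](C)(C)C(C)(C)C | intermediate
4 | tiglaldehyde, (E)-2-methylbut-2-enal | C/C=C(\C)C=O | starting material
5 | (1R,2S,6S)-2-[(tert-butyldimethylsilyloxy)methyl]-1,6-dimethylcyclohex-3-ene-1-carbaldehyde (ring A; C14, C15, H10 β; C6 formyl and C9 silyloxymethyl α) | O=C[C@@]1(C)[C@H](C=CC[C@@H]1C)CO[Si](C)(C)C(C)(C)C | intermediate
6 | C6 dimethyl acetal of 5 | COC(OC)[C@@]1(C)[C@H](C=CC[C@@H]1C)CO[Si](C)(C)C(C)(C)C | intermediate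
7 | ring A enone, C1=C2–C3=O, C6 dimethyl acetal, C9 silyl ether | COC(OC)[C@@]1(C)[C@H](C=CC(=O)[C@@H]1C)CO[Si](C)(C)C(C)(C)C | intermediate
8 | ring A C3 ketone, C6 dimethyl acetal, C9 silyl ether | COC(OC)[C@@]1(C)[C@H](CCC(=O)[C@@H]1C)CO[Si](C)(C)C(C)(C)C | intermediate
9 | 3β-alcohol (OH cis to C14 and C15) | COC(OC)[C@@]1(C)[C@H](CC[C@H](O)[C@@H]1C)CO[Si](C)(C)C(C)(C)C | intermediate
10 | 3β-methanesulfonate of 9 | COC(OC)[C@@]1(C)[C@H](CC[C@H](OS(C)(=O)=O)[C@@H]1C)CO[Si](C)(C)C(C)(C)C | intermediate
11 | 3β-mesyloxy C6 aldehyde | O=C[C@@]1(C)[C@H](CC[C@H](OS(C)(=O)=O)[C@@H]1C)CO[Si](C)(C)C(C)(C)C | intermediate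
12 | 2-[(tert-butyldimethylsilyloxy)methyl]-7-methoxy-1,8-dimethyl-6-oxabicyclo[3.2.1]octane (oxygen bridges C6 and C3α; C7 of the bicycle is eremophilane C6) | COC2[C@@]1(C)[C@H](CC[C@@H](O2)[C@@H]1C)CO[Si](C)(C)C(C)(C)C | intermediate
13 | (7-methoxy-1,8-dimethyl-6-oxabicyclo[3.2.1]octan-2-yl)methanol | COC2[C@@]1(C)[C@H](CC[C@@H](O2)[C@@H]1C)CO | intermediate
14 | 7-methoxy-1,8-dimethyl-6-oxabicyclo[3.2.1]octane-2-carbaldehyde | COC2[C@@]1(C)[C@H](CC[C@@H](O2)[C@@H]1C)C=O | intermediate
15 | 1,3-dithiane | C1CSCSC1 | starting material
16 | 3-chloro-2-methylpropene | C=C(C)CCl | starting material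
17 | 2-lithio-1,3-dithiane | [Li]C1SCCCS1 | intermediate
18 | 2-(2-methylprop-2-en-1-yl)-1,3-dithiane | C=C(C)CC1SCCCS1 | intermediate
19 | 2-lithio-2-(2-methylprop-2-en-1-yl)-1,3-dithiane | [Li]C1(CC(C)=C)SCCCS1 | intermediate
20 | lithium alkoxide of the C9 carbinol (C8 as the 2-substituted dithiane) | COC2[C@@]1(C)[C@H](CC[C@@H](O2)[C@@H]1C)[C@@H](O[Li])C3(CC(C)=C)SCCCS3 | intermediate
21 | C9 tert-butyldimethylsilyl ether of the C8-dithiane carbinol | COC2[C@@]1(C)[C@H](CC[C@@H](O2)[C@@H]1C)[C@@H](O[Si](C)(C)C(C)(C)C)C3(CC(C)=C)SCCCS3 | intermediate
22 | 1-(bridged acetal)-1-(tert-butyldimethylsilyloxy)-4-methylpent-4-en-2-one (C8 ketone) | COC2[C@@]1(C)[C@H](CC[C@@H](O2)[C@@H]1C)[C@@H](O[Si](C)(C)C(C)(C)C)C(=O)CC(C)=C | intermediate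
23 | bridged lactol (C6 hemiacetal with O3) | OC2[C@@]1(C)[C@H](CC[C@@H](O2)[C@@H]1C)[C@@H](O[Si](C)(C)C(C)(C)C)C(=O)CC(C)=C | intermediate
24 | aldol: 3α,6-dihydroxy-9β-silyloxy-eremophil-11-en-8-one | C=C(C)C1C(O)[C@@]2(C)[C@H](CC[C@@H](O)[C@@H]2C)[C@@H](O[Si](C)(C)C(C)(C)C)C1=O | intermediate
25 | 3α-hydroxy-9β-(tert-butyldimethylsilyloxy)-10βH-eremophila-6,11-dien-8-one | C=C(C)C1=C[C@@]2(C)[C@H](CC[C@@H](O)[C@@H]2C)[C@@H](O[Si](C)(C)C(C)(C)C)C1=O | intermediate
26 | 3α-hydroxy-9β-(tert-butyldimethylsilyloxy)-10βH-eremophil-11-en-8-one (7β-isopropenyl) | C=C(C)[C@H]1C[C@@]2(C)[C@H](CC[C@@H](O)[C@@H]2C)[C@@H](O[Si](C)(C)C(C)(C)C)C1=O | intermediate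
27 | 3α,9β-dihydroxy-10βH-eremophil-11-en-8-one | C=C(C)[C@H]1C[C@@]2(C)[C@H](CC[C@@H](O)[C@@H]2C)[C@@H](O)C1=O | intermediate
28 | angelic acid, (Z)-2-methylbut-2-enoic acid | C/C=C(/C)C(=O)O | starting material
29 | angelic 2,4,6-trichlorobenzoic anhydride | C/C=C(/C)C(=O)OC(=O)c1c(Cl)cc(Cl)cc1Cl | intermediate
30 | 3α-[(Z)-2-methylbut-2-enoyloxy]-9β-hydroxy-10βH-eremophil-11-en-8-one (3-monoangelate) | C=C(C)[C@H]1C[C@@]2(C)[C@H](CC[C@@H](OC(=O)/C(C)=C\C)[C@@H]2C)[C@@H](O)C1=O | intermediate
31 | 3α,9β-bis[(Z)-2-methylbut-2-enoyloxy]-10βH-eremophil-11-en-8-one, CNP0174755.1 | C=C(C)[C@H]1C[C@@]2(C)[C@H](CC[C@@H](OC(=O)/C(C)=C\C)[C@@H]2C)[C@@H](OC(=O)/C(C)=C\C)C1=O | target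

## Step count and least certain steps

Total: 18 steps. Longest linear sequence: 17 steps (steps 1 to 11 and 13 to 18); step 12 is the one-step branch to 18.

Step 3 (key step). The β-substituted, α-branched enal is a sluggish dienophile, so the cycloaddition may need temperatures at which exo addition, loss of facial control or acid-induced oligomerisation of 3 compete. The choice of the catalyst antipode rests on the formyl C–H···O binding model; should the sense of induction prove to be the opposite one, the (S) catalyst is used in its place. Fallback, setting out from 3 and 4: EtAlCl2 (CH2Cl2, −78 °C) gives the racemic endo adduct F1. F1 is condensed with (1R,2R)-N,N'-dimethyl-1,2-diphenylethane-1,2-diamine, and the imidazolidine of the (1R,2S,6S)-aldehyde F2 is separated by chromatography from the diastereomeric imidazolidine of the enantiomeric aldehyde F3, which is discarded. Hydrolysis of F2 on wet silica gel returns the route at 5.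

Step 5. Poor site selectivity is the likely failure: the allyl radical formed at C3 can be trapped at C1 (transposed enone), and abstraction at C10 is a second leak, because both ends of the allyl system have similar surroundings. Fallback, setting out from 6: SeO2 (cat.) with t-BuOOH hydroxylates the allylic methylene by an ene reaction followed by a [2,3]-shift, which returns oxygen to the carbon that lost hydrogen and so cannot transpose, to give the C3 allylic alcohol F4. Oxidation of F4 with MnO2 returns the route at 7.

Step 7 (with step 9). The facial selectivity of hydride delivery may be lower than argued, or reversed, because the two chairs of 8 are close in energy; in step 9, attack of methoxide at sulfur or elimination through the minor chair could compete with ring closure. Fallback, setting out from 8: if reduction gives the 3α-alcohol F5, F5 is not mesylated but treated with pyridinium p-toluenesulfonate and 4 Å molecular sieves in CH2Cl2, where intramolecular transacetalisation with loss of methanol (retention at C3) returns the route at 12. Both C3 epimers therefore converge on the same bridged acetal.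

Step 13. Enolisation of the α-branched aldehyde by the hindered, strongly basic 2-alkyl dithiane anion and erosion of Felkin–Anh control are the likely failures. Fallback, setting out from 14: the smaller parent anion 17 is added to give the C9 carbinol of the unsubstituted dithiane F6. F6 is converted by n-BuLi (2 equiv) into its O,C-dilithio derivative F7, which is C-alkylated with 16 to give the alkoxide 20; this is silylated as in step 13 and so returns the route at 21.

Step 16. Protonation of the dienolate on the wrong face, migration of the double bond into conjugation during any attempt to equilibrate C7, and slow hydride addition to the neopentyl C6 are the likely failures. Fallback, setting out from 25: RhCl(PPh3)3 and Et3SiH give, by 1,4-hydrosilylation with silylation of O3, the isolable triethylsilyl dienol ether F8. Buffered HF·pyridine at low temperature then protonates C7 under non-basic conditions and removes all three silyl groups, which returns the route at 27.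

Step 18. Z to E isomerisation of the acyl donor, incomplete acylation of the second hydroxyl, and amine-induced epimerisation or double-bond migration at C7 during the heating are the likely failures. Fallback, setting out from 27: both hydroxyls are acylated with 2-[bis(2,2,2-trifluoroethoxy)phosphoryl]propanoic acid (carbodiimide, rt) to give the bis(phosphonopropionate) F9. A Still–Gennari olefination of F9 with acetaldehyde (K2CO3, 18-crown-6, toluene, −20 °C) builds both Z-enoates on the esters and returns the route at 31.

## Further compounds

F1 | step 3 | racemic endo adduct (racemate of 5; the (1R,2S,6S) enantiomer is drawn) | O=C[C@@]1(C)[C@H](C=CC[C@@H]1C)CO[Si](C)(C)C(C)(C)C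
F2 | step 3 | imidazolidine of (1R,2S,6S)-5 with (1R,2R)-N,N'-dimethyl-1,2-diphenylethane-1,2-diamine | CN1[C@H](c2ccccc2)[C@@H](c2ccccc2)N(C)C1[C@@]3(C)[C@H](C=CC[C@@H]3C)CO[Si](C)(C)C(C)(C)C
F3 | step 3 | diastereomeric imidazolidine of the (1S,2R,6R)-aldehyde with the same diamine | CN1[C@H](c2ccccc2)[C@@H](c2ccccc2)N(C)C1[C@]3(C)[C@@H](C=CC[C@H]3C)CO[Si](C)(C)C(C)(C)C
F4 | step 5 | C3 allylic alcohol of 6 (C1=C2 kept; C3 epimer mixture) | COC(OC)[C@@]1(C)[C@H](C=CC(O)[C@@H]1C)CO[Si](C)(C)C(C)(C)C
F5 | step 7 | 3α-alcohol (C3 epimer of 9) | COC(OC)[C@@]1(C)[C@H](CC[C@@H](O)[C@@H]1C)CO[Si](C)(C)C(C)(C)C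
F6 | step 13 | C9 carbinol of the unsubstituted dithiane | COC2[C@@]1(C)[C@H](CC[C@@H](O2)[C@@H]1C)[C@@H](O)C3SCCCS3
F7 | step 13 | O,C-dilithio derivative of F6 | COC2[C@@]1(C)[C@H](CC[C@@H](O2)[C@@H]1C)[C@@H](O[Li])C3([Li])SCCCS3
F8 | step 16 | C8 triethylsilyl dienol ether with 3α-triethylsilyloxy and 9β-tert-butyldimethylsilyloxy groups | C=C(C)C1=C(O[Si](CC)(CC)CC)[C@H](O[Si](C)(C)C(C)(C)C)[C@H]2CC[C@@H](O[Si](CC)(CC)CC)[C@H](C)[C@@]2(C)C1
F9 | step 18 | 3α,9β-bis{2-[bis(2,2,2-trifluoroethoxy)phosphoryl]propanoyloxy}-10βH-eremophil-11-en-8-one | C=C(C)[C@H]1C[C@@]2(C)[C@H](CC[C@@H](OC(=O)C(C)P(=O)(OCC(F)(F)F)OCC(F)(F)F)[C@@H]2C)[C@@H](OC(=O)C(C)P(=O)(OCC(F)(F)F)OCC(F)(F)F)C1=O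
A1 | alternative 1 | 1-methoxy-3,4-dimethyl-2-vinylbicyclo[2.2.2]oct-5-en-2-ol (vinyl and C3 methyl syn to the alkene bridge) | C1C[C@@]2(C)C=C[C@]1(OC)[C@](O)(C=C)[C@@H]2C
A2 | alternative 1 | cis-fused C3 ketone with C8=C9 methyl enol ether | C1C[C@@]2(C)[C@H](CCC(=O)[C@@H]2C)C=C1OC
A3 | alternative 2 | (R)-2,3-dimethyl-4-(2-oxobut-3-en-1-yl)cyclohex-2-en-1-one | CC1=C(C)C(=O)CC[C@@H]1CC(=O)C=C
A4 | alternative 2 | cis-fused 4,5-dimethyldecalin-3,8-dione (eremophilane numbering) | C1C[C@@]2(C)[C@H](CCC(=O)[C@@H]2C)CC1=O
A5 | alternative 3 | 2-(methoxymethoxy)-4-methyl-3-{2-[(2R,3R)-3-methyloxiran-2-yl]ethyl}phenol | Cc1ccc(O)c(OCOC)c1CC[C@H]1O[C@@H]1C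
A6 | alternative 3 | 3-hydroxy-9-(methoxymethoxy)-eremophila-6,9-dien-8-one lacking the isopropenyl group | C1=C[C@@]2(C)C(CC[C@@H](O)[C@@H]2C)=C(OCOC)C1=O
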